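**Plan**

- Retrosynthesis: the 4'-O–Si bond, the 3-O–CH3 bond and the oxidation level of C3/C4 are adjusted last. Ring C is then opened at C3–C4 (reductive coupling of two aldehyde carbons), then at O1–C2 (phenol alkylation by an α-bromo arylacetate). Ring A is simplified at the 7-O–prenyl bond, the C4a–CHO bond and the C5–O bond.
- Enabling feature: C3 and C4 of the pyranone ring C are adjacent carbons that both carry oxygen, and they are already linked through C4a–C8a–O1–C2. Two aldehyde carbons on that tether can therefore be joined by a ketyl radical.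
- Forward: the ring A salicylaldehyde is made from 2-methoxyresorcinol (steps 1–6) and the ring B bromo ester from methyl homovanillate (steps 7–8). They are joined at O1–C2 (step 9) and adjusted to the dialdehyde (steps 10–11). Ring C closes at C3–C4 (step 12), followed by oxidation to the flavonol, 3-O-methylation and desilylation (steps 13–15).
- Stereochemistry: the target has no stereocentre. C2, C3 and C4 of the flavan-3,4-diol arise as a racemic diastereomer mixture and are all removed in step 13.

Key step: step 12

Assumption: the target is achiral (no stereocentre, and the prenyl double bond carries two identical methyl groups), so there is no enantiomer to select and racemic intermediates are used throughout.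

**Route**

Step 1
Reactants: 1 2-methoxybenzene-1,3-diol (2-methoxyresorcinol)
Product: 2 2-methoxy-1,3-bis(methoxymethoxy)benzene
Conditions: NaH (2.4 equiv), MOMCl (2.4 equiv), DMF, 0 °C → rt
Reagents that add atoms: chloromethyl methyl ether, COCCl
Why: Williamson-type O-alkylation of both phenoxides gives the bis-MOM ether, which is inert to the iridium catalyst of step 2 and later directs the ortho-lithiation of step 4.

Step 2
Reactants: 2 2-methoxy-1,3-bis(methoxymethoxy)benzene
Product: 4 4-methoxy-3,5-bis(methoxymethoxy)phenol, via arylboronic pinacol ester 3 (not isolated)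
Conditions: [Ir(OMe)(cod)]2 (cat.), dtbpy (cat.), B2pin2 (0.6 equiv), THF, 80 °C; then aq. NaOH, 30% H2O2, 0 °C → rt
Reagents that add atoms: hydrogen peroxide, OO; bis(pinacolato)diboron, CC1(C)OB(OC1(C)C)B1OC(C)(C)C(C)(C)O1 (boron present in 3 only)
Why: Iridium-catalysed C–H borylation is sterically controlled and should take the only ring C–H with no ortho substituent (C5, para to the methoxy group); basic peroxide then oxidises the C–B bond to the phenol at the same carbon.

Step 3
Reactants: 4 4-methoxy-3,5-bis(methoxymethoxy)phenol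
Product: 5 2,5-dimethoxy-1,3-bis(methoxymethoxy)benzene
Conditions: MeI, K2CO3, acetone, 45 °C
Reagents that add atoms: iodomethane, CI
Why: Williamson methylation of the single free phenol installs the oxygen substituent that becomes the 5-methoxy group of the flavone.

Step 4
Reactants: 5 2,5-dimethoxy-1,3-bis(methoxymethoxy)benzene
Product: 7 3,6-dimethoxy-2,4-bis(methoxymethoxy)benzaldehyde, via aryllithium 6 (not isolated)
Conditions: n-BuLi (1.2 equiv), TMEDA, THF, 0 °C; DMF, −78 °C → rt; H2O
Reagents that add atoms: N,N-dimethylformamide, CN(C)C=O; n-butyllithium, [Li]CCCC (lithium present in 6 only)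
Why: Directed ortho-metalation takes place at the one kind of ring C–H, flanked by a MOM ether and a methoxy group, and formylation of the aryllithium with DMF gives a single regioisomer because the two ring hydrogens are equivalent.

Step 5
Reactants: 7 3,6-dimethoxy-2,4-bis(methoxymethoxy)benzaldehyde
Product: 8 2,4-dihydroxy-3,6-dimethoxybenzaldehyde
Conditions: conc. HCl (cat.), MeOH, 50 °C
Reagents that add atoms: none
Why: Acid-catalysed acetal exchange with methanol removes both MOM ethers, while the aryl methyl ethers and the aldehyde are stable under these conditions.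

Step 6
Reactants: 8 2,4-dihydroxy-3,6-dimethoxybenzaldehyde; 9 1-bromo-3-methylbut-2-ene (prenyl bromide)
Product: 10 2-hydroxy-3,6-dimethoxy-4-(3-methylbut-2-enyloxy)benzaldehyde
Conditions: K2CO3 (1.05 equiv), acetone, rt
Reagents that add atoms: none
Why: Regioselective Williamson etherification is expected at the 4-hydroxyl, which is para to the formyl group, more acidic and not tied up in the hydrogen bond to the carbonyl that deactivates the 2-hydroxyl.

Step 7
Reactants: 11 methyl 2-(4-hydroxy-3-methoxyphenyl)acetate (methyl homovanillate)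
Product: 12 methyl 2-(3-methoxy-4-triisopropylsilyloxyphenyl)acetate
Conditions: TIPSCl, imidazole, DMF, rt
Reagents that add atoms: chlorotriisopropylsilane, CC(C)[Si](Cl)(C(C)C)C(C)C
Why: Silylation of the phenol gives the most base-stable common aryl silyl ether, which should survive carbonate, hydride, samarium(II) and oxidants and is removed by fluoride at the end without touching the prenyl ether.

Step 8
Reactants: 12 methyl 2-(3-methoxy-4-triisopropylsilyloxyphenyl)acetate
Product: 15 methyl 2-bromo-2-(3-methoxy-4-triisopropylsilyloxyphenyl)acetate (racemic), via lithium enolate 13 (not isolated), via silyl ketene acetal 14 (not isolated)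
Conditions: LiHMDS, THF, −78 °C; TMSCl; then NBS, −78 → 0 °C
Reagents that add atoms: N-bromosuccinimide, O=C1CCC(=O)N1Br; chlorotrimethylsilane, C[Si](C)(C)Cl (silicon present in 14 only); lithium hexamethyldisilazide, [Li]N([Si](C)(C)C)[Si](C)(C)C (lithium present in 13 only)
Why: Electrophilic α-bromination of the silyl ketene acetal places bromine only on the benzylic carbon and avoids the ring bromination that a free NBS reaction of this electron-rich arene could give; the new centre is racemic and is destroyed later.

Step 9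
Reactants: 10 2-hydroxy-3,6-dimethoxy-4-(3-methylbut-2-enyloxy)benzaldehyde; 15 methyl 2-bromo-2-(3-methoxy-4-triisopropylsilyloxyphenyl)acetate (racemic)
Product: 16 methyl 2-[2-formyl-3,6-dimethoxy-5-(3-methylbut-2-enyloxy)phenoxy]-2-(3-methoxy-4-triisopropylsilyloxyphenyl)acetate (racemic)
Conditions: K2CO3, acetone, 45 °C
Reagents that add atoms: none
Why: Williamson O-alkylation of the remaining phenol by the activated benzylic α-bromo ester forms the O1–C2 bond, and mild carbonate in acetone should spare the aryl silyl ether and avoid the aldol closure to a benzofuran that harsher base brings on.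

Step 10
Reactants: 16 methyl 2-[2-formyl-3,6-dimethoxy-5-(3-methylbut-2-enyloxy)phenoxy]-2-(3-methoxy-4-triisopropylsilyloxyphenyl)acetate (racemic)
Product: 17 2-[2-(hydroxymethyl)-3,6-dimethoxy-5-(3-methylbut-2-enyloxy)phenoxy]-2-(3-methoxy-4-triisopropylsilyloxyphenyl)ethanol (racemic)
Conditions: DIBAL-H (5 equiv), CH2Cl2, −78 → 0 °C; aq. Rochelle salt
Reagents that add atoms: none
Why: Hydride reduction with DIBAL-H takes both the ester and the aryl aldehyde to the primary alcohols, so that the two carbons can be brought to the aldehyde level together in the next step; the neutral tartrate work-up protects the acid-sensitive benzylic alcohol.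

Step 11
Reactants: 17 2-[2-(hydroxymethyl)-3,6-dimethoxy-5-(3-methylbut-2-enyloxy)phenoxy]-2-(3-methoxy-4-triisopropylsilyloxyphenyl)ethanol (racemic)
Product: 18 2-[1-(3-methoxy-4-triisopropylsilyloxyphenyl)-2-oxoethoxy]-3,6-dimethoxy-4-(3-methylbut-2-enyloxy)benzaldehyde (racemic)
Conditions: Dess–Martin periodinane (2.6 equiv), pyridine, CH2Cl2, 0 °C → rt; crude product used at once
Reagents that add atoms: none
Why: Pyridine-buffered Dess–Martin oxidation converts both primary alcohols into aldehydes under near-neutral conditions, without the chloride and strong base of activated-DMSO methods that could ionise the electron-rich benzylic position or enolise the α-aryloxy aldehyde.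

Step 12
Reactants: 18 2-[1-(3-methoxy-4-triisopropylsilyloxyphenyl)-2-oxoethoxy]-3,6-dimethoxy-4-(3-methylbut-2-enyloxy)benzaldehyde (racemic)
Product: 19 5,8-dimethoxy-2-(3-methoxy-4-triisopropylsilyloxyphenyl)-7-(3-methylbut-2-enyloxy)chromane-3,4-diol (racemic mixture of diastereomers, 3,4-cis expected to predominate)
Conditions: SmI2 (2.5 equiv), t-BuOH (3 equiv), THF (0.01 M in 18, slow addition), −78 °C; pH 7 buffer
Reagents that add atoms: none
Why: Samarium diiodide transfers one electron to the conjugated aryl aldehyde to give a samarium(III) ketyl at C4, which adds to the samarium-coordinated α-aryloxy aldehyde carbon C3; a second electron and protonation by t-BuOH then give the diol. The closest known reaction type is the SmI2-mediated intramolecular pinacol coupling of 1,6-dialdehydes, which gives cyclic cis-1,2-diols. Ring C closes by 6-exo-trig attack of the C4 ketyl on the C3 carbonyl, with the tether running through C4a, C8a, O1 and C2. The new centres C3 and C4 should be cis because both oxygens are held on samarium in a chelated transition state, and the aryl group at the existing C2 centre should lie pseudo-equatorial; neither outcome matters because all three centres are removed in step 13. The step needs ketyl formation and ring closure to outrun reductive loss of the aryloxide from C2 and intermolecular coupling, which the more easily reduced aryl aldehyde, the fast six-membered closure, the low temperature and the high dilution are expected to secure.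

Step 13
Reactants: 19 5,8-dimethoxy-2-(3-methoxy-4-triisopropylsilyloxyphenyl)-7-(3-methylbut-2-enyloxy)chromane-3,4-diol (racemic diastereomer mixture)
Product: 21 3-hydroxy-5,8-dimethoxy-2-(3-methoxy-4-triisopropylsilyloxyphenyl)-7-(3-methylbut-2-enyloxy)chromen-4-one, via flavan-3,4-dione 20 (not isolated)
Conditions: IBX (3.5 equiv), DMSO, rt → 40 °C
Reagents that add atoms: none
Why: IBX oxidation of a 1,2-diol gives the 1,2-dione without glycol cleavage, and the dione should enolise through its acidic C2–H to the aromatic 3-hydroxychromen-4-one, which removes the stereocentres at C2, C3 and C4.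

Step 14
Reactants: 21 3-hydroxy-5,8-dimethoxy-2-(3-methoxy-4-triisopropylsilyloxyphenyl)-7-(3-methylbut-2-enyloxy)chromen-4-one
Product: 22 3,5,8-trimethoxy-2-(3-methoxy-4-triisopropylsilyloxyphenyl)-7-(3-methylbut-2-enyloxy)chromen-4-one
Conditions: MeI, K2CO3, acetone, rt → 40 °C
Reagents that add atoms: iodomethane, CI
Why: Williamson methylation of the acidic enolic 3-hydroxyl is standard for flavonols, and dry carbonate in acetone should leave the triisopropylsilyl ether in place so that the 4'-oxygen is not methylated.

Step 15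
Reactants: 22 3,5,8-trimethoxy-2-(3-methoxy-4-triisopropylsilyloxyphenyl)-7-(3-methylbut-2-enyloxy)chromen-4-one
Product: 23 2-(4-hydroxy-3-methoxyphenyl)-3,5,8-trimethoxy-7-(3-methylbut-2-enyloxy)chromen-4-one (4'-hydroxy-3,5,8,3'-tetramethoxy-7-prenyloxyflavone)
Conditions: TBAF, AcOH, THF, 0 °C
Reagents that add atoms: none
Why: Fluoride-induced cleavage of the aryl Si–O bond frees the 4'-phenol under buffered conditions that leave the prenyl ether, the methyl ethers and the chromone untouched.

**Compound list**

1 | 2-methoxybenzene-1,3-diol (2-methoxyresorcinol) | COc1c(O)cccc1O | starting material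
2 | 2-methoxy-1,3-bis(methoxymethoxy)benzene | COCOc1cccc(OCOC)c1OC | intermediate
3 | 2-[4-methoxy-3,5-bis(methoxymethoxy)phenyl]-4,4,5,5-tetramethyl-1,3,2-dioxaborolane | COCOc1cc(B2OC(C)(C)C(C)(C)O2)cc(OCOC)c1OC | intermediate (not isolated)
4 | 4-methoxy-3,5-bis(methoxymethoxy)phenol | COCOc1cc(O)cc(OCOC)c1OC | intermediate
5 | 2,5-dimethoxy-1,3-bis(methoxymethoxy)benzene | COCOc1cc(OC)cc(OCOC)c1OC | intermediate
6 | [3,6-dimethoxy-2,4-bis(methoxymethoxy)phenyl]lithium | [Li]c1c(OC)cc(OCOC)c(OC)c1OCOC | intermediate (not isolated)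
7 | 3,6-dimethoxy-2,4-bis(methoxymethoxy)benzaldehyde | O=Cc1c(OC)cc(OCOC)c(OC)c1OCOC | intermediate
8 | 2,4-dihydroxy-3,6-dimethoxybenzaldehyde | O=Cc1c(OC)cc(O)c(OC)c1O | intermediate
9 | 1-bromo-3-methylbut-2-ene (prenyl bromide) | CC(C)=CCBr | starting material
10 | 2-hydroxy-3,6-dimethoxy-4-(3-methylbut-2-enyloxy)benzaldehyde | O=Cc1c(OC)cc(OCC=C(C)C)c(OC)c1O | intermediate
11 | methyl 2-(4-hydroxy-3-methoxyphenyl)acetate (methyl homovanillate) | COC(=O)Cc1ccc(O)c(OC)c1 | starting material
12 | methyl 2-(3-methoxy-4-triisopropylsilyloxyphenyl)acetate | COC(=O)Cc1ccc(O[Si](C(C)C)(C(C)C)C(C)C)c(OC)c1 | intermediate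
13 | lithium 1-methoxy-2-(3-methoxy-4-triisopropylsilyloxyphenyl)ethenolate (enolate geometry not defined) | COC([O-])=Cc1ccc(O[Si](C(C)C)(C(C)C)C(C)C)c(OC)c1.[Li+] | intermediate (not isolated)
14 | [1-methoxy-2-(3-methoxy-4-triisopropylsilyloxyphenyl)ethenyl]oxy-trimethylsilane (E/Z mixture) | COC(O[Si](C)(C)C)=Cc1ccc(O[Si](C(C)C)(C(C)C)C(C)C)c(OC)c1 | intermediate (not isolated)
15 | methyl 2-bromo-2-(3-methoxy-4-triisopropylsilyloxyphenyl)acetate (racemic) | COC(=O)C(Br)c1ccc(O[Si](C(C)C)(C(C)C)C(C)C)c(OC)c1 | intermediate
16 | methyl 2-[2-formyl-3,6-dimethoxy-5-(3-methylbut-2-enyloxy)phenoxy]-2-(3-methoxy-4-triisopropylsilyloxyphenyl)acetate (racemic) | COC(=O)C(Oc1c(OC)c(OCC=C(C)C)cc(OC)c1C=O)c1ccc(O[Si](C(C)C)(C(C)C)C(C)C)c(OC)c1 | intermediate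
17 | 2-[2-(hydroxymethyl)-3,6-dimethoxy-5-(3-methylbut-2-enyloxy)phenoxy]-2-(3-methoxy-4-triisopropylsilyloxyphenyl)ethanol (racemic) | OCC(Oc1c(OC)c(OCC=C(C)C)cc(OC)c1CO)c1ccc(O[Si](C(C)C)(C(C)C)C(C)C)c(OC)c1 | intermediate
18 | 2-[1-(3-methoxy-4-triisopropylsilyloxyphenyl)-2-oxoethoxy]-3,6-dimethoxy-4-(3-methylbut-2-enyloxy)benzaldehyde (racemic) | O=CC(Oc1c(OC)c(OCC=C(C)C)cc(OC)c1C=O)c1ccc(O[Si](C(C)C)(C(C)C)C(C)C)c(OC)c1 | intermediate
19 | 5,8-dimethoxy-2-(3-methoxy-4-triisopropylsilyloxyphenyl)-7-(3-methylbut-2-enyloxy)chromane-3,4-diol (racemic diastereomer mixture) | COc1cc(C2Oc3c(OC)c(OCC=C(C)C)cc(OC)c3C(O)C2O)ccc1O[Si](C(C)C)(C(C)C)C(C)C | intermediate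
20 | 5,8-dimethoxy-2-(3-methoxy-4-triisopropylsilyloxyphenyl)-7-(3-methylbut-2-enyloxy)chromane-3,4-dione (racemic) | COc1cc(C2Oc3c(OC)c(OCC=C(C)C)cc(OC)c3C(=O)C2=O)ccc1O[Si](C(C)C)(C(C)C)C(C)C | intermediate (not isolated)
21 | 3-hydroxy-5,8-dimethoxy-2-(3-methoxy-4-triisopropylsilyloxyphenyl)-7-(3-methylbut-2-enyloxy)chromen-4-one | COc1cc(-c2oc3c(OC)c(OCC=C(C)C)cc(OC)c3c(=O)c2O)ccc1O[Si](C(C)C)(C(C)C)C(C)C | intermediate
22 | 3,5,8-trimethoxy-2-(3-methoxy-4-triisopropylsilyloxyphenyl)-7-(3-methylbut-2-enyloxy)chromen-4-one | COc1cc(-c2oc3c(OC)c(OCC=C(C)C)cc(OC)c3c(=O)c2OC)ccc1O[Si](C(C)C)(C(C)C)C(C)C | intermediate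
23 | 2-(4-hydroxy-3-methoxyphenyl)-3,5,8-trimethoxy-7-(3-methylbut-2-enyloxy)chromen-4-one | COc1cc(-c2oc3c(OC)c(OCC=C(C)C)cc(OC)c3c(=O)c2OC)ccc1O | target

**Step count and risks**

Total step count: 15. Longest linear sequence: 13 steps (steps 1–6, then 9–15); the ring B branch (steps 7–8) joins at step 9.

Steps most likely to fail:

1. Step 12. A ketyl formed at the aliphatic aldehyde may take up a second electron and expel the aryloxide (cleavage of the C2–O1 bond), or the aryl ketyl may couple intermolecularly or be reduced to the benzylic alcohol before it cyclises. The fallback gives up the C3–C4 closure and builds ring C by aldol union and cyclodehydration; it sets out from 5 and comes back at 22.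
   - The aryllithium 6, generated from 5 as in step 4, would be acylated with N,2-dimethoxy-N-methylacetamide to give 1-[3,6-dimethoxy-2,4-bis(methoxymethoxy)phenyl]-2-methoxyethanone F1.
   - Vanillin would be silylated (TIPSCl, imidazole) to 3-methoxy-4-triisopropylsilyloxybenzaldehyde F2.
   - The lithium enolate of F1 (LDA, THF, −78 °C) would add to F2 to give the aldol 1-[3,6-dimethoxy-2,4-bis(methoxymethoxy)phenyl]-3-hydroxy-2-methoxy-3-(3-methoxy-4-triisopropylsilyloxyphenyl)propan-1-one F3.
   - Dess–Martin oxidation would give the 1,3-diketone 1-[3,6-dimethoxy-2,4-bis(methoxymethoxy)phenyl]-2-methoxy-3-(3-methoxy-4-triisopropylsilyloxyphenyl)propane-1,3-dione F4.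
   - HCl in methanol would remove both MOM groups and close the pyranone by cyclodehydration to 7-hydroxy-3,5,8-trimethoxy-2-(3-methoxy-4-triisopropylsilyloxyphenyl)chromen-4-one F5.
   - 7-O-Prenylation with 9 (K2CO3, acetone) would then give 22, and step 15 completes the route. The prenyl ether enters only after the acidic steps.

2. Step 11. The very electron-rich benzylic alcohol may ionise or be over-oxidised, and the enolisable α-aryloxy aldehyde may decompose during oxidation and isolation. The fallback reaches the dialdehyde by partial reduction of the ester instead of oxidation of the diol; it sets out from 16, bypasses 17 and comes back at 18.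
   - The aryl aldehyde of 16 would be masked with trimethyl orthoformate and PPTS in methanol as methyl 2-[2-(dimethoxymethyl)-3,6-dimethoxy-5-(3-methylbut-2-enyloxy)phenoxy]-2-(3-methoxy-4-triisopropylsilyloxyphenyl)acetate F6.
   - DIBAL-H (1.1 equiv, −78 °C) would stop at the aldehyde, helped by the α-aryloxy group, giving 2-[2-(dimethoxymethyl)-3,6-dimethoxy-5-(3-methylbut-2-enyloxy)phenoxy]-2-(3-methoxy-4-triisopropylsilyloxyphenyl)acetaldehyde F7.
   - The highly labile electron-rich acetal would be hydrolysed with PPTS in aqueous acetone immediately before step 12 to give 18.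

3. Step 9. O-Alkylation of the hindered, hydrogen-bonded phenol may be slow, so that solvolysis of the ionisable benzylic bromide, intramolecular aldol closure of the product towards a benzofuran, or loss of the silyl group under the basic conditions takes over. The fallback forms the O1–C2 bond by carbene O–H insertion under neutral conditions; it sets out from 12 (with 10) and comes back at 16.
   - Regitz diazo transfer to 12 (p-acetamidobenzenesulfonyl azide, DBU, MeCN) would give methyl 2-diazo-2-(3-methoxy-4-triisopropylsilyloxyphenyl)acetate F8.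
   - Slow addition of F8 to 10 with Rh2(OAc)4 (cat.) in CH2Cl2 would give 16 by rhodium-carbenoid insertion into the phenol O–H bond.

**Further compounds**

F1 | step 12 | 1-[3,6-dimethoxy-2,4-bis(methoxymethoxy)phenyl]-2-methoxyethanone | COCC(=O)c1c(OC)cc(OCOC)c(OC)c1OCOC
F2 | step 12 | 3-methoxy-4-triisopropylsilyloxybenzaldehyde | O=Cc1ccc(O[Si](C(C)C)(C(C)C)C(C)C)c(OC)c1
F3 | step 12 | 1-[3,6-dimethoxy-2,4-bis(methoxymethoxy)phenyl]-3-hydroxy-2-methoxy-3-(3-methoxy-4-triisopropylsilyloxyphenyl)propan-1-one (racemic diastereomer mixture) | COCOc1cc(OC)c(C(=O)C(OC)C(O)c2ccc(O[Si](C(C)C)(C(C)C)C(C)C)c(OC)c2)c(OCOC)c1OC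
F4 | step 12 | 1-[3,6-dimethoxy-2,4-bis(methoxymethoxy)phenyl]-2-methoxy-3-(3-methoxy-4-triisopropylsilyloxyphenyl)propane-1,3-dione (racemic) | COCOc1cc(OC)c(C(=O)C(OC)C(=O)c2ccc(O[Si](C(C)C)(C(C)C)C(C)C)c(OC)c2)c(OCOC)c1OC
F5 | step 12 | 7-hydroxy-3,5,8-trimethoxy-2-(3-methoxy-4-triisopropylsilyloxyphenyl)chromen-4-one | COc1cc(-c2oc3c(OC)c(O)cc(OC)c3c(=O)c2OC)ccc1O[Si](C(C)C)(C(C)C)C(C)C
F6 | step 11 | methyl 2-[2-(dimethoxymethyl)-3,6-dimethoxy-5-(3-methylbut-2-enyloxy)phenoxy]-2-(3-methoxy-4-triisopropylsilyloxyphenyl)acetate (racemic) | COC(=O)C(Oc1c(OC)c(OCC=C(C)C)cc(OC)c1C(OC)OC)c1ccc(O[Si](C(C)C)(C(C)C)C(C)C)c(OC)c1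
F7 | step 11 | 2-[2-(dimethoxymethyl)-3,6-dimethoxy-5-(3-methylbut-2-enyloxy)phenoxy]-2-(3-methoxy-4-triisopropylsilyloxyphenyl)acetaldehyde (racemic) | O=CC(Oc1c(OC)c(OCC=C(C)C)cc(OC)c1C(OC)OC)c1ccc(O[Si](C(C)C)(C(C)C)C(C)C)c(OC)c1
F8 | step 9 | methyl 2-diazo-2-(3-methoxy-4-triisopropylsilyloxyphenyl)acetate | COC(=O)C(=[N+]=[N-])c1ccc(O[Si](C(C)C)(C(C)C)C(C)C)c(OC)c1
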